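**Plan**
1. Retrosynthesis: after removal of eight O-benzyl groups, both bonds to the central catechol ring are cut in one operation: C2–C1' (flavanone C2 to the aryl carbon) and C6'–C8'' (the neighbouring aryl carbon to C8 of the flavone).
2. This leaves three components: 5,7-bis(benzyloxy)chromone, 4,5-bis(benzyloxy)benzyne (from a 2-silylaryl triflate) and the 8-boronic acid of tetra-O-benzylluteolin.
3. Enabling feature: the central ring carries its two flavonoid substituents on adjacent carbons C1' and C6' and its oxygens on C3' and C4', so it maps onto a symmetrical 4,5-dioxybenzyne that is difunctionalised across its triple bond without any regiochemical question. Ring A of the flavone has no hydrogen ortho to C8'' (C7''–O and C8a''–O1'').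
4. Forward: all ring systems are brought in preformed. The three-component step forms first the biaryl bond (aryl–palladium adds to the aryne) and then the C2–C1' bond (the new aryl–palladium adds to the chromone). Hydrogenolysis ends the route.
5. Stereochemistry: the single stereocentre, C2 (R), is set in the key step by a chiral pyridine–oxazoline ligand on palladium and is kept by using only neutral conditions afterwards.

Key step: step 8

Assumption: the configuration of the biaryl axis between C6' and C8'' is not given in the target, so the axis is treated as not configurationally defined and rotamers about it count as one compound.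

**Step 1**
Reactants: 1 luteolin
Product: 2 5,7,3',4'-tetra-O-benzylluteolin
Conditions: BnBr (6 equiv), Cs2CO3, n-Bu4NI (cat.), DMF, 80 °C
Reagents that add atoms: benzyl bromide, BrCc1ccccc1
Why: Williamson ether synthesis in which Cs2CO3 and excess benzyl bromide should alkylate all four phenols, including the hydrogen-bonded 5-OH, giving ethers that are removable at the end under neutral conditions.

**Step 2**
Reactants: 2 5,7,3',4'-tetra-O-benzylluteolin
Product: 3 8-iodo-5,7,3',4'-tetra-O-benzylluteolin
Conditions: NIS (1.1 equiv), CF3CO2H (cat.), CH2Cl2/MeCN, 0 °C to rt, dark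
Reagents that add atoms: N-iodosuccinimide, O=C1CCC(=O)N1I
Why: Electrophilic aromatic iodination in which ring A is the most electron-rich ring and, with O5 alkylated, C8 (flanked by O7 and the ring oxygen) is more accessible than C6 (between two benzyloxy groups), while ring B is deactivated by conjugation with the pyranone.

**Step 3**
Reactants: 3 8-iodo-5,7,3',4'-tetra-O-benzylluteolin
Product: 4 5,7,3',4'-tetra-O-benzylluteolin-8-boronic acid pinacol ester
Conditions: B2pin2, PdCl2(dppf) (5 mol%), KOAc, dioxane, 90 °C
Reagents that add atoms: bis(pinacolato)diboron, CC1(C)OB(OC1(C)C)B1OC(C)(C)C(C)(C)O1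
Why: Miyaura borylation (oxidative addition of zerovalent palladium into the C8–I bond, acetate-assisted transmetalation with the diboron, reductive elimination), a reaction type with close precedent on 8-iodoflavone ethers.

**Step 4**
Reactants: 4 5,7,3',4'-tetra-O-benzylluteolin-8-boronic acid pinacol ester
Product: 5 (5,7,3',4'-tetra-O-benzylluteolin-8-yl)boronic acid
Conditions: NaIO4, NH4OAc, acetone/H2O, rt; used without storage
Reagents that add atoms: water, O
Why: Oxidative cleavage of the pinacol ester, in which hydrolysis at boron is pulled to completion because periodate cleaves the released pinacol to acetone under buffered, nearly neutral conditions that spare the benzyl ethers and the flavone.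

**Step 5**
Reactants: 6 5,7-dihydroxy-4H-chromen-4-one
Product: 7 5,7-bis(benzyloxy)-4H-chromen-4-one
Conditions: BnBr (3 equiv), Cs2CO3, n-Bu4NI (cat.), DMF, 70 °C
Reagents that add atoms: benzyl bromide, BrCc1ccccc1
Why: Williamson ether synthesis of both phenols, so that no phenoxide is present later to add to the aryne.

**Step 6**
Reactants: 8 3,4-bis(benzyloxy)phenol
Product: 9 4,5-bis(benzyloxy)-2-bromophenol
Conditions: NBS (1.0 equiv), CH2Cl2, 0 °C
Reagents that add atoms: N-bromosuccinimide, O=C1CCC(=O)N1Br
Why: Electrophilic aromatic bromination directed ortho by the free hydroxyl, at the ortho position that is para to the 3-benzyloxy group and not flanked by two oxygens.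

**Step 7**
Reactants: 9 4,5-bis(benzyloxy)-2-bromophenol
Product: 12 4,5-bis(benzyloxy)-2-(trimethylsilyl)phenyl trifluoromethanesulfonate, via aryl trimethylsilyl ether 10 (not isolated), via lithium 2-silylphenoxide 11 (not isolated)
Conditions: HN(SiMe3)2, THF, reflux, then evaporation; n-BuLi (1.05 equiv), THF, −78 °C to rt; Tf2O, −78 °C
Reagents that add atoms: hexamethyldisilazane, C[Si](C)(C)N[Si](C)(C)C; trifluoromethanesulfonic anhydride, O=S(=O)(OS(=O)(=O)C(F)(F)F)C(F)(F)F
Why: O-Silylation, bromine–lithium exchange (much faster at −78 °C than benzylic deprotonation of the benzyl ethers) and retro-Brook rearrangement (1,3 O-to-C silyl shift) place silicon ortho to the phenoxide, which is then trapped as the triflate.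

**Step 8**
Reactants: 5 (5,7,3',4'-tetra-O-benzylluteolin-8-yl)boronic acid (1.0 equiv); 12 4,5-bis(benzyloxy)-2-(trimethylsilyl)phenyl trifluoromethanesulfonate (1.3 equiv); 7 5,7-bis(benzyloxy)-4H-chromen-4-one (1.5 equiv)
Product: 14 (2R)-5,7-bis(benzyloxy)-2-{4,5-bis(benzyloxy)-2-[5,7-bis(benzyloxy)-2-(3,4-bis(benzyloxy)phenyl)-4-oxo-4H-chromen-8-yl]phenyl}chroman-4-one, via 4,5-bis(benzyloxy)benzyne 13 (not isolated)
Conditions: Pd(OCOCF3)2 (10 mol%), (S)-4-tert-butyl-2-(pyridin-2-yl)-4,5-dihydrooxazole [(S)-t-BuPyOx] (12 mol%), NH4PF6 (30 mol%), CsF (3 equiv), H2O (5 equiv), ClCH2CH2Cl/MeCN (4:1), 50 °C, 12 added slowly by syringe pump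
Reagents that add atoms: none
Why: Proposed new method: Transmetalation of 5 to the cationic divalent palladium–PyOx complex gives a flavon-8-yl palladium species that carbopalladates the strained triple bond of aryne 13 (released slowly from 12 by fluoride); the resulting 2-(flavon-8-yl)aryl palladium species adds across C2=C3 of chromone 7 to form the aryl–C2 bond, and protonolysis of the palladium enolate by water returns the catalyst. The closest known reaction types are the PyOx–palladium-catalysed asymmetric conjugate addition of arylboronic acids to chromones and cationic-palladium cascades in which an arylboronic acid adds across an alkyne and the new organopalladium then adds to an enone; aryl–palladium carbopalladation of arynes is also established, but their merger is new. No ring is closed, since the step is a three-component assembly around the central ring on preformed ring systems. The C2 stereocentre is set in the enone insertion by the tert-butyl group of the (S)-ligand, which by the steric model used for cyclic enones should deliver the aryl to the face that gives (2R); the sense is to be confirmed with a simple arylboronic acid and the (R)-ligand used if it proves opposite. The step needs chemoselectivity (aryne uptake before chromone uptake, only one aryne, no palladium migration), and the substrate secures it: both positions ortho to C8 of 5 carry oxygen, so the first aryl–palladium is too hindered to add to 7 yet takes up the unhindered aryne and has no ortho hydrogen for a 1,4-palladium shift or cyclopalladation, whereas after insertion palladium sits on a carbon with one free ortho position and adds to 7 (the β-aryl-substituted C2=C3 of the flavone is not a competing acceptor). Regioselectivity is not an issue because 13 is symmetrical.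

**Step 9**
Reactants: 14 (2R)-5,7-bis(benzyloxy)-2-{4,5-bis(benzyloxy)-2-[5,7-bis(benzyloxy)-2-(3,4-bis(benzyloxy)phenyl)-4-oxo-4H-chromen-8-yl]phenyl}chroman-4-one
Product: 15 (2R)-2-{2-[2-(3,4-dihydroxyphenyl)-5,7-dihydroxy-4-oxo-4H-chromen-8-yl]-4,5-dihydroxyphenyl}-5,7-dihydroxychroman-4-one
Conditions: H2 (1 atm), 10% Pd/C, THF/MeOH (1:1), rt, stopped at full debenzylation
Reagents that add atoms: none
Why: Hydrogenolysis of the eight aryl benzyl ethers on palladium under neutral conditions at room temperature should leave the flavone C2=C3 bond, the flavanone C2–O bond and the base-labile C2 stereocentre untouched.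

**Compound list**
1 | luteolin | O=c1cc(-c2ccc(O)c(O)c2)oc2cc(O)cc(O)c12 | starting material
2 | 5,7,3',4'-tetra-O-benzylluteolin; 5,7-bis(benzyloxy)-2-[3,4-bis(benzyloxy)phenyl]-4H-chromen-4-one | O=c1cc(-c2ccc(OCc3ccccc3)c(OCc3ccccc3)c2)oc2cc(OCc3ccccc3)cc(OCc3ccccc3)c12 | intermediate
3 | 8-iodo-5,7,3',4'-tetra-O-benzylluteolin | O=c1cc(-c2ccc(OCc3ccccc3)c(OCc3ccccc3)c2)oc2c(I)c(OCc3ccccc3)cc(OCc3ccccc3)c12 | intermediate
4 | 5,7,3',4'-tetra-O-benzylluteolin-8-boronic acid pinacol ester | O=c1cc(-c2ccc(OCc3ccccc3)c(OCc3ccccc3)c2)oc2c(B3OC(C)(C)C(C)(C)O3)c(OCc3ccccc3)cc(OCc3ccccc3)c12 | intermediate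
5 | (5,7,3',4'-tetra-O-benzylluteolin-8-yl)boronic acid | O=c1cc(-c2ccc(OCc3ccccc3)c(OCc3ccccc3)c2)oc2c(B(O)O)c(OCc3ccccc3)cc(OCc3ccccc3)c12 | intermediate
6 | 5,7-dihydroxy-4H-chromen-4-one | O=c1ccoc2cc(O)cc(O)c12 | starting material
7 | 5,7-bis(benzyloxy)-4H-chromen-4-one | O=c1ccoc2cc(OCc3ccccc3)cc(OCc3ccccc3)c12 | intermediate
8 | 3,4-bis(benzyloxy)phenol | Oc1ccc(OCc2ccccc2)c(OCc2ccccc2)c1 | starting material
9 | 4,5-bis(benzyloxy)-2-bromophenol | Oc1cc(OCc2ccccc2)c(OCc2ccccc2)cc1Br | intermediate
10 | [4,5-bis(benzyloxy)-2-bromophenoxy]trimethylsilane | C[Si](C)(C)Oc1cc(OCc2ccccc2)c(OCc2ccccc2)cc1Br | intermediate (not isolated)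
11 | lithium 4,5-bis(benzyloxy)-2-(trimethylsilyl)phenoxide | [Li+].[O-]c1cc(OCc2ccccc2)c(OCc2ccccc2)cc1[Si](C)(C)C | intermediate (not isolated)
12 | 4,5-bis(benzyloxy)-2-(trimethylsilyl)phenyl trifluoromethanesulfonate | C[Si](C)(C)c1cc(OCc2ccccc2)c(OCc2ccccc2)cc1OS(=O)(=O)C(F)(F)F | intermediate
13 | 4,5-bis(benzyloxy)benzyne (1,2-didehydro-4,5-bis(benzyloxy)benzene) | C1#CC=C(OCc2ccccc2)C(OCc2ccccc2)=C1 | intermediate (not isolated)
14 | (2R)-5,7-bis(benzyloxy)-2-{4,5-bis(benzyloxy)-2-[5,7-bis(benzyloxy)-2-(3,4-bis(benzyloxy)phenyl)-4-oxo-4H-chromen-8-yl]phenyl}chroman-4-one | O=C1C[C@H](c2cc(OCc3ccccc3)c(OCc3ccccc3)cc2-c2c(OCc3ccccc3)cc(OCc3ccccc3)c3c(=O)cc(-c4ccc(OCc5ccccc5)c(OCc5ccccc5)c4)oc23)Oc2cc(OCc3ccccc3)cc(OCc3ccccc3)c21 | intermediate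
15 | (2R)-2-{2-[2-(3,4-dihydroxyphenyl)-5,7-dihydroxy-4-oxo-4H-chromen-8-yl]-4,5-dihydroxyphenyl}-5,7-dihydroxychroman-4-one | O=C1C[C@H](c2cc(O)c(O)cc2-c2c(O)cc(O)c3c(=O)cc(-c4ccc(O)c(O)c4)oc23)Oc2cc(O)cc(O)c21 | target

**Step count**
Total: 9 steps. Longest linear sequence: 6 steps (steps 1, 2, 3, 4, 8, 9).

**Steps most likely to fail**

Step 8. What may go wrong:
- direct addition of the first aryl–palladium to the chromone without uptake of the aryne, or uptake of more than one aryne;
- protodeboronation of the doubly ortho-oxygenated boronic acid, or protonolysis of an aryl–palladium species before the next insertion;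
- O–H addition of water or the boronic acid to the aryne, or protodesilylation of the aryne precursor;
- fluoride-induced reversible opening of the flavanone ring, with loss of enantiopurity;
- poor facial selectivity caused by the bulky ortho substituent.

The fallback is stepwise, uses known chemistry, sets out from 4 and comes back at 14. Suzuki–Miyaura coupling of 4 with bromophenol 9 (Pd(OAc)2, 2-dicyclohexylphosphino-2',6'-dimethoxybiphenyl, K3PO4, toluene/H2O, 90 °C) should give the biaryl phenol 5,7-bis(benzyloxy)-2-[3,4-bis(benzyloxy)phenyl]-8-[4,5-bis(benzyloxy)-2-hydroxyphenyl]-4H-chromen-4-one F1. Triflation (Tf2O, pyridine, CH2Cl2, 0 °C) should give the corresponding aryl trifluoromethanesulfonate F2. Miyaura borylation (B2pin2, PdCl2(dppf), KOAc, dioxane, 90 °C) should give the biaryl pinacol boronate F3. Rhodium-catalysed asymmetric 1,4-addition (Hayashi–Miyaura reaction) of F3 to chromone 7 ([RhCl(C2H4)2]2, (R)-BINAP, aqueous K3PO4, dioxane, 50 °C) would then form the same C2–C1' bond and give 14. The sense of induction is to be confirmed on 7 with a simple arylboronic acid.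

Step 3. What may go wrong: hydrodeiodination in place of borylation at the hindered, electron-rich C8, and protodeboronation of the boron compounds on handling. The fallback reverses the polarity of the biaryl coupling so that boron never sits on C8; it sets out from 3 and comes back at 14. Miyaura borylation of bromophenol 9 (B2pin2, PdCl2(dppf), KOAc, dioxane, 90 °C) should give 4,5-bis(benzyloxy)-2-(4,4,5,5-tetramethyl-1,3,2-dioxaborolan-2-yl)phenol F4. Suzuki–Miyaura coupling of F4 with iodide 3 (Pd(OAc)2, 2-dicyclohexylphosphino-2',6'-dimethoxybiphenyl, K3PO4, toluene/H2O, 90 °C) should give the biaryl phenol F1, which is carried through F2 and F3 to 14 as described for step 8.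

Step 9. What may go wrong: over-reduction of the flavone C2=C3 bond, hydrogenolytic opening of the benzylic C2–O bond of the flavanone, or incomplete cleavage of the eight ethers. The fallback is a non-reductive debenzylation that sets out from 14 and comes back at 15: BCl3 with pentamethylbenzene as cation scavenger, CH2Cl2, −78 °C, then methanol quench. It makes no new compound.

**Further compounds**
F1 | step 8 | 5,7-bis(benzyloxy)-2-[3,4-bis(benzyloxy)phenyl]-8-[4,5-bis(benzyloxy)-2-hydroxyphenyl]-4H-chromen-4-one | O=c1cc(-c2ccc(OCc3ccccc3)c(OCc3ccccc3)c2)oc2c(-c3cc(OCc4ccccc4)c(OCc4ccccc4)cc3O)c(OCc3ccccc3)cc(OCc3ccccc3)c12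
F2 | step 8 | 4,5-bis(benzyloxy)-2-{5,7-bis(benzyloxy)-2-[3,4-bis(benzyloxy)phenyl]-4-oxo-4H-chromen-8-yl}phenyl trifluoromethanesulfonate | O=c1cc(-c2ccc(OCc3ccccc3)c(OCc3ccccc3)c2)oc2c(-c3cc(OCc4ccccc4)c(OCc4ccccc4)cc3OS(=O)(=O)C(F)(F)F)c(OCc3ccccc3)cc(OCc3ccccc3)c12
F3 | step 8 | 5,7-bis(benzyloxy)-2-[3,4-bis(benzyloxy)phenyl]-8-[4,5-bis(benzyloxy)-2-(4,4,5,5-tetramethyl-1,3,2-dioxaborolan-2-yl)phenyl]-4H-chromen-4-one | O=c1cc(-c2ccc(OCc3ccccc3)c(OCc3ccccc3)c2)oc2c(-c3cc(OCc4ccccc4)c(OCc4ccccc4)cc3B4OC(C)(C)C(C)(C)O4)c(OCc3ccccc3)cc(OCc3ccccc3)c12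
F4 | step 3 | 4,5-bis(benzyloxy)-2-(4,4,5,5-tetramethyl-1,3,2-dioxaborolan-2-yl)phenol | Oc1cc(OCc2ccccc2)c(OCc2ccccc2)cc1B1OC(C)(C)C(C)(C)O1
F0 | step 9 | none | none
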